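## Retrosynthetic overview

1. Eriolangin ⇐ desilylation and 6-O-angeloylation of α-methylene lactone 23; the cis-lactone (C7–C11 cis to C8–O) and the trans C6–OH arise together when a phosphonoacetate tethered on C8–O opens a 6,7-epoxide, followed by HWE methylenation with CH2O.
2. Epoxy alcohol ⇐ anti-epoxidation and ester reduction of cyclohexadienyl acetate 17, which comes from retro-Claisen/E1cB unravelling of the oxa-bridged tricycle 14 (C1–C10 cut, C5=C10 formed, C8–O kept).
3. 14 ⇐ intramolecular furan Diels–Alder reaction (IMDAF) of methylidene β-keto ester 13: this builds the carbocycle, and the C4 methyl on the tether fixes C8.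
4. C4 ⇐ SN2 opening of (R)-β-butyrolactone by a 2-furyl copper reagent, then Arndt–Eistert homologation and Claisen acylation.
5. Ring order: cyclohexene (with a temporary oxa-bridge and a temporary ring A) → epoxide → γ-lactone.

Assumption: locants C1–C15 are those of eriolangin (C4 side-chain stereocentre, C5=C10 ring alkene, C6 O-angelate, C7/C8 lactone fusion, C11–C13 lactone, C14 ring CH2OH), and (R)-β-butyrolactone (the lactone of poly-hydroxybutyrate-derived (R)-3-hydroxybutanoic acid) is bought.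

## Route

Step 1
Reactants: 1 furan; 2 (R)-β-butyrolactone [(R)-4-methyloxetan-2-one]
Product: 5 (S)-3-(furan-2-yl)butanoic acid, via 2-furyllithium 3 (not isolated), via 2-furylmagnesium bromide 4 (not isolated)
Conditions: n-BuLi, THF, 0 °C; MgBr2·OEt2; CuI (10 mol %), Me2S, −30 °C, then 2; aq. HCl
Reagents that add atoms: none
Why: Cu(I)-catalysed SN2 ring opening of the strained β-lactone at the β-carbon (alkyl–oxygen cleavage, as known for aryl Grignard reagents) goes with inversion, so (R)-2 gives the (S)-configured C4 centre, the only stereocentre that is bought.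

Step 2
Reactants: 5 (S)-3-(furan-2-yl)butanoic acid
Product: 7 (S)-1-diazo-4-(furan-2-yl)pentan-2-one, via mixed carbonic anhydride 6 (not isolated)
Conditions: i-BuOCOCl, N-methylmorpholine, THF, −15 °C; then CH2N2, Et2O, 0 °C
Reagents that add atoms: diazomethane C=[N+]=[N-]
Why: Mixed-anhydride activation and C-acylation of diazomethane (first half of an Arndt–Eistert homologation) avoid acid that would harm the furan and do not touch the stereocentre.

Step 3
Reactants: 7 (S)-1-diazo-4-(furan-2-yl)pentan-2-one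
Product: 9 (S)-4-(furan-2-yl)pentanoic acid, via ketene 8 (not isolated)
Conditions: PhCO2Ag (10 mol %), Et3N, THF/H2O (9:1), rt, dark
Reagents that add atoms: water O
Why: Silver-catalysed Wolff rearrangement gives the ketene, which water traps as the one-carbon-homologated acid; the migrating CH2 carries the remote stereocentre along unchanged.

Step 4
Reactants: 9 (S)-4-(furan-2-yl)pentanoic acid
Product: 11 methyl (6S)-2-[(dimethylamino)methyl]-6-(furan-2-yl)-3-oxoheptanoate (C2 epimers), via acyl imidazolide 10 (not isolated)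
Conditions: CDI, THF, rt; then LiCH(CH2NMe2)CO2Me [Me2NCH2CH2CO2Me (2.2 equiv), LDA, THF, −78 °C], −78 → −30 °C; AcOH
Reagents that add atoms: methyl 3-(dimethylamino)propanoate COC(=O)CCN(C)C
Why: Crossed Claisen acylation of a β-amino ester enolate by the acyl imidazolide gives the β-keto ester already carrying a masked exo-methylene group (a Mannich base), with C6 untouched.

Step 5
Reactants: 11 methyl (6S)-2-[(dimethylamino)methyl]-6-(furan-2-yl)-3-oxoheptanoate
Product: 14 methyl (4S,4aR,7R,8aR)-4-methyl-1-oxo-1,2,3,4,4a,7,8,8a-octahydro-4a,7-epoxynaphthalene-8a-carboxylate (5,6-alkene; IMDAF adduct), via trimethylammonium iodide 12 (not isolated), via methylidene keto ester 13 (not isolated)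
Conditions: MeI, CH2Cl2, rt; aq. NaHCO3, 0 °C; then CH2Cl2 (0.02 M), 23 °C, 24 h
Reagents that add atoms: none
Why: N-methylation and E1cB loss of Me3N unmask the doubly activated 2-methylidene-3-oxo ester, which undergoes an intramolecular Diels–Alder reaction with the furan (IMDAF) through the exo-tether transition state in which the C4 methyl is equatorial on the forming six-membered ring (anti to the forming C5–C10 bond, away from furan H-3 and 1,3 to the endo ester), so (4S) is expected to dictate the (5R,8R) face.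

Step 6
Reactants: 14 IMDAF adduct
Product: 17 methyl (5R)-5-acetoxy-2-[(2S)-5-methoxy-5-oxopentan-2-yl]cyclohexa-1,3-diene-1-carboxylate, via bridged ester enolate 15 (not isolated), via dienol alkoxide 16 (not isolated)
Conditions: LiOMe (1.05 equiv), THF, −40 → 0 °C; then Ac2O, DMAP (cat.), 0 °C
Reagents that add atoms: lithium methoxide [Li+].[O-]C; acetic anhydride CC(=O)OC(C)=O
Why: Methoxide attacks the non-enolisable ketone (retro-Claisen/retro-Dieckmann), the released C10 ester enolate opens the strained oxa-bridge by E1cB β-elimination (C5=C10 formed, C8–O− kept) and the alkoxide is acetylated in situ, leaving C4 and C8 unchanged.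

Step 7
Reactants: 17 dienyl acetate
Product: 18 methyl (1R,5R,6S)-5-acetoxy-2-[(2S)-5-methoxy-5-oxopentan-2-yl]-7-oxabicyclo[4.1.0]hept-2-ene-3-carboxylate (6,7-epoxide trans to C8–OAc)
Conditions: m-CPBA, NaHCO3, CH2Cl2, 0 °C → rt
Reagents that add atoms: m-CPBA O=C(OO)c1cccc(Cl)c1
Why: Prilezhaev epoxidation takes the γ,δ-alkene (the α,β-alkene is deactivated by the ester) and, with the hydroxyl masked as acetate so that no hydrogen-bond delivery operates, the face anti to the allylic C8 acetoxy group, which sets the future C6–O configuration.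

Step 8
Reactants: 18 epoxy acetate diester
Product: 19 (1R,5R,6S)-3-(hydroxymethyl)-2-[(2S)-5-hydroxypentan-2-yl]-7-oxabicyclo[4.1.0]hept-2-en-5-ol
Conditions: DIBAL-H (7 equiv), CH2Cl2, −78 → −20 °C; Rochelle salt
Reagents that add atoms: none
Why: DIBAL-H reduces both methyl esters by 1,2-addition to primary alcohols and cleaves the acetate, conditions under which γ,δ-epoxy enoates are known to keep the epoxide.

Step 9
Reactants: 19 epoxy triol
Product: 20 (1R,5R,6S)-3-{[(tert-butyldimethylsilyl)oxy]methyl}-2-{(2S)-5-[(tert-butyldimethylsilyl)oxy]pentan-2-yl}-7-oxabicyclo[4.1.0]hept-2-en-5-ol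
Conditions: TBSCl (2.1 equiv), imidazole, CH2Cl2, −20 → 0 °C
Reagents that add atoms: tert-butyldimethylsilyl chloride CC(C)(C)[Si](C)(C)Cl
Why: Silylation is selective for the two primary hydroxyls over the hindered secondary C8 hydroxyl next to the epoxide.

Step 10
Reactants: 20 bis-TBS epoxy alcohol
Product: 21 C8 diethylphosphonoacetate of 20
Conditions: (EtO)2P(O)CH2CO2H, DCC, DMAP (cat.), CH2Cl2, 0 °C → rt
Reagents that add atoms: diethylphosphonoacetic acid CCOP(=O)(OCC)CC(=O)O
Why: Steglich esterification places the C11–C12 nucleophile on C8–O, the face on which the C7–C11 bond must form.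

Step 11
Reactants: 21 phosphonoacetate
Product: 23 6-O-deangeloyl-1,14-di-O-TBS-eriolangin (α-methylene cis-lactone with free C6–OH), via phosphono lactone 22 (not isolated)
Conditions: NaH (1.1 equiv), THF/DMF (4:1), 0 → 50 °C; then (CH2O)n, 0 °C → rt
Reagents that add atoms: formaldehyde (as paraformaldehyde) C=O
Why: The phosphonate carbanion opens the epoxide intramolecularly by SN2 attack at C7 (5-exo, anti to the epoxide oxygen, inversion at C7) to give the cis-fused γ-lactone with C6–OH trans to it, and the resulting α-phosphono lactone anion undergoes Horner–Wadsworth–Emmons olefination with formaldehyde.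

Step 12
Reactants: 23 hydroxy α-methylene lactone
Product: 24 1,14-di-O-TBS-eriolangin
Conditions: angelic acid, 2,4,6-Cl3C6H2COCl, Et3N, toluene, rt, 2 h; then 23, 80 °C
Reagents that add atoms: angelic acid C/C=C(/C)C(=O)O
Why: Yamaguchi-type esterification through the 2,4,6-trichlorobenzoyl mixed anhydride without DMAP acylates the hindered allylic C6 hydroxyl with retention and without Z→E isomerisation of the angelate.

Step 13
Reactants: 24 1,14-di-O-TBS-eriolangin
Product: 25 eriolangin
Conditions: HF·pyridine, pyridine, THF, 0 °C → rt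
Reagents that add atoms: none
Why: Buffered fluoride cleaves both primary TBS ethers (Si–O cleavage) without touching the angelate or the α-methylene lactone.

## Compound list

1 | furan | c1ccoc1 | starting material
2 | (R)-β-butyrolactone [(R)-4-methyloxetan-2-one] | C[C@@H]1CC(=O)O1 | starting material
3 | 2-furyllithium | [Li]c1ccco1 | intermediate
4 | 2-furylmagnesium bromide | Br[Mg]c1ccco1 | intermediate
5 | (S)-3-(furan-2-yl)butanoic acid | C[C@@H](CC(=O)O)c1ccco1 | intermediate
6 | (S)-3-(furan-2-yl)butanoic isobutyl carbonic anhydride | C[C@@H](CC(=O)OC(=O)OCC(C)C)c1ccco1 | intermediate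
7 | (S)-1-diazo-4-(furan-2-yl)pentan-2-one | C[C@@H](CC(=O)C=[N+]=[N-])c1ccco1 | intermediate
8 | (S)-4-(furan-2-yl)pent-1-en-1-one (ketene) | C[C@@H](CC=C=O)c1ccco1 | intermediate
9 | (S)-4-(furan-2-yl)pentanoic acid | C[C@@H](CCC(=O)O)c1ccco1 | intermediate
10 | (S)-4-(furan-2-yl)-1-(imidazol-1-yl)pentan-1-one | C[C@@H](CCC(=O)n1ccnc1)c1ccco1 | intermediate
11 | methyl (6S)-2-[(dimethylamino)methyl]-6-(furan-2-yl)-3-oxoheptanoate (C2 epimers) | C[C@@H](CCC(=O)C(CN(C)C)C(=O)OC)c1ccco1 | intermediate
12 | [(6S)-6-(furan-2-yl)-2-(methoxycarbonyl)-3-oxoheptyl]trimethylammonium iodide | C[C@@H](CCC(=O)C(C[N+](C)(C)C)C(=O)OC)c1ccco1.[I-] | intermediate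
13 | methyl (6S)-6-(furan-2-yl)-2-methylidene-3-oxoheptanoate | C[C@@H](CCC(=O)C(=C)C(=O)OC)c1ccco1 | intermediate
14 | methyl (4S,4aR,7R,8aR)-4-methyl-1-oxo-1,2,3,4,4a,7,8,8a-octahydro-4a,7-epoxynaphthalene-8a-carboxylate (5,6-alkene; 4S,5R,8R,10R in eriolangin numbering) | C[C@H]1CCC(=O)[C@@]2(C(=O)OC)C[C@@H]3C=C[C@]12O3 | intermediate
15 | lithium ester enolate of methyl (1R,4R)-1-[(2S)-5-methoxy-5-oxopentan-2-yl]-7-oxabicyclo[2.2.1]hept-5-ene-2-carboxylate | C[C@@H](CCC(=O)OC)[C@@]12C=C[C@@H](CC1=C(OC)[O-])O2.[Li+] | intermediate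
16 | lithium alkoxide of methyl (5R)-5-hydroxy-2-[(2S)-5-methoxy-5-oxopentan-2-yl]cyclohexa-1,3-diene-1-carboxylate | C[C@@H](CCC(=O)OC)C1=C(C(=O)OC)C[C@@H]([O-])C=C1.[Li+] | intermediate
17 | methyl (5R)-5-acetoxy-2-[(2S)-5-methoxy-5-oxopentan-2-yl]cyclohexa-1,3-diene-1-carboxylate | C[C@@H](CCC(=O)OC)C1=C(C(=O)OC)C[C@@H](OC(C)=O)C=C1 | intermediate
18 | methyl (1R,5R,6S)-5-acetoxy-2-[(2S)-5-methoxy-5-oxopentan-2-yl]-7-oxabicyclo[4.1.0]hept-2-ene-3-carboxylate | C[C@@H](CCC(=O)OC)C1=C(C(=O)OC)C[C@@H](OC(C)=O)[C@@H]2O[C@H]12 | intermediate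
19 | (1R,5R,6S)-3-(hydroxymethyl)-2-[(2S)-5-hydroxypentan-2-yl]-7-oxabicyclo[4.1.0]hept-2-en-5-ol | C[C@@H](CCCO)C1=C(CO)C[C@@H](O)[C@@H]2O[C@H]12 | intermediate
20 | (1R,5R,6S)-3-{[(tert-butyldimethylsilyl)oxy]methyl}-2-{(2S)-5-[(tert-butyldimethylsilyl)oxy]pentan-2-yl}-7-oxabicyclo[4.1.0]hept-2-en-5-ol | C[C@@H](CCCO[Si](C)(C)C(C)(C)C)C1=C(CO[Si](C)(C)C(C)(C)C)C[C@@H](O)[C@@H]2O[C@H]12 | intermediate
21 | 5-O-[2-(diethoxyphosphoryl)acetyl] ester of 20 | C[C@@H](CCCO[Si](C)(C)C(C)(C)C)C1=C(CO[Si](C)(C)C(C)(C)C)C[C@@H](OC(=O)CP(=O)(OCC)OCC)[C@@H]2O[C@H]12 | intermediate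
22 | 11-(diethoxyphosphoryl)-11,13-dihydro-13-nor analogue of 23 (α-phosphono cis-lactone; sodium salt at C11 in the flask, drawn neutral; C11 epimers) | CCOP(=O)(OCC)C1C(=O)O[C@@H]2CC(CO[Si](C)(C)C(C)(C)C)=C([C@@H](C)CCCO[Si](C)(C)C(C)(C)C)[C@@H](O)[C@H]12 | intermediate
23 | 6-O-deangeloyl-1,14-di-O-TBS-eriolangin | C=C1C(=O)O[C@@H]2CC(CO[Si](C)(C)C(C)(C)C)=C([C@@H](C)CCCO[Si](C)(C)C(C)(C)C)[C@@H](O)[C@H]12 | intermediate
24 | 1,14-di-O-TBS-eriolangin | C=C1C(=O)O[C@@H]2CC(CO[Si](C)(C)C(C)(C)C)=C([C@@H](C)CCCO[Si](C)(C)C(C)(C)C)[C@@H](OC(=O)/C(C)=C\C)[C@H]12 | intermediate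
25 | eriolangin (4S,6S,7R,8R) | C=C1C(=O)O[C@@H]2CC(CO)=C([C@@H](C)CCCO)[C@@H](OC(=O)/C(C)=C\C)[C@H]12 | target

## Step count and risks

Total step count: 13. Longest linear sequence: 13 (fully linear from 1 and 2).

Most likely to fail:

Step 5 (release of the labile methylidene keto ester 13 and the reversible furan Diels–Alder reaction). The risks are Michael addition or polymerisation of 13 under the amine/bicarbonate conditions, an unfavourable equilibrium, and an untested diastereoselectivity. The fallback sets out from 9 and comes back at 13. Acid 9 is activated as 10 as in step 4 but condensed with the lithium enolate of methyl propanoate (LDA, THF, −78 °C) to give methyl (6S)-6-(furan-2-yl)-2-methyl-3-oxoheptanoate F1. PhSeCl/pyridine (CH2Cl2, 0 °C) gives methyl (6S)-6-(furan-2-yl)-2-methyl-3-oxo-2-(phenylselanyl)heptanoate F2. H2O2 (CH2Cl2, 0 °C) gives methyl (6S)-6-(furan-2-yl)-2-methyl-3-oxo-2-(phenylseleninyl)heptanoate F3, whose selenoxide syn-elimination (only the methyl group has β-hydrogens) releases 13 under neutral, amine-free conditions at 0–20 °C. 13 then cyclises to 14, if needed with Me2AlCl (1.1 equiv, −78 °C) to hold the adduct as its chelate before step 6.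

Step 11 (ester-tethered carbanion opening a vinyl epoxide). The risks are the s-trans ester preference, competing attack at the allylic C6, and sluggish SN2 by a stabilised anion. The fallback sets out from 20 and comes back at 23. Alcohol 20 is acylated with acryloyl chloride (i-Pr2NEt, CH2Cl2, −20 °C) to the C8 acrylate of 20 F4. PMe3 (0.5–1 equiv, t-BuOH/THF, rt) then promotes an intramolecular Morita–Baylis–Hillman-type alkylation: the phosphine adds to the acrylate, the resulting enolate opens the epoxide at C7 in the same 5-exo sense, and loss of PMe3 gives the α-methylene lactone 23 directly, without stoichiometric base or a separate olefination.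

Step 12 (angeloylation of a hindered allylic alcohol). The risks are slow acylation and Z→E isomerisation to the tiglate. The fallback sets out from 23 and comes back at 24, building the angelate on the alcohol instead of transferring it. Alcohol 23 is esterified with 2-[bis(2,2,2-trifluoroethoxy)phosphoryl]propanoic acid (DCC, DMAP, CH2Cl2) to the 6-O-{2-[bis(2,2,2-trifluoroethoxy)phosphoryl]propanoyl} derivative of 23 F5. KHMDS/18-crown-6 (THF, −78 °C) gives the potassium phosphonate carbanion of F5 F6, and a Z-selective Still–Gennari olefination with acetaldehyde gives the (Z)-2-methylbut-2-enoate 24.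

## Further compounds

F1 | step 5 | methyl (6S)-6-(furan-2-yl)-2-methyl-3-oxoheptanoate | C[C@@H](CCC(=O)C(C)C(=O)OC)c1ccco1
F2 | step 5 | methyl (6S)-6-(furan-2-yl)-2-methyl-3-oxo-2-(phenylselanyl)heptanoate | C[C@@H](CCC(=O)C(C)([Se]c1ccccc1)C(=O)OC)c1ccco1
F3 | step 5 | methyl (6S)-6-(furan-2-yl)-2-methyl-3-oxo-2-(phenylseleninyl)heptanoate | C[C@@H](CCC(=O)C(C)([Se](=O)c1ccccc1)C(=O)OC)c1ccco1
F4 | step 11 | C8 acrylate of 20 | C[C@@H](CCCO[Si](C)(C)C(C)(C)C)C1=C(CO[Si](C)(C)C(C)(C)C)C[C@@H](OC(=O)C=C)[C@@H]2O[C@H]12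
F5 | step 12 | 6-O-{2-[bis(2,2,2-trifluoroethoxy)phosphoryl]propanoyl} derivative of 23 | C=C1C(=O)O[C@@H]2CC(CO[Si](C)(C)C(C)(C)C)=C([C@@H](C)CCCO[Si](C)(C)C(C)(C)C)[C@@H](OC(=O)C(C)P(=O)(OCC(F)(F)F)OCC(F)(F)F)[C@H]12
F6 | step 12 | potassium phosphonate carbanion of F5 | C=C1C(=O)O[C@@H]2CC(CO[Si](C)(C)C(C)(C)C)=C([C@@H](C)CCCO[Si](C)(C)C(C)(C)C)[C@@H](OC(=O)[C-](C)P(=O)(OCC(F)(F)F)OCC(F)(F)F)[C@H]12.[K+]
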